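Everything rests on taking ring A apart at C8a–C8, C6–C7 and C4a–C8a into an enantiopure siloxyalkyne and a 3-benzyloxyvinylketene. The feature exploited is C8 of ring A: it carries the (R)-1-arylethyl group and lies between the oxygenated carbons C7 and C8a, with the third oxygen at C5. One thermal benzannulation builds the phloroglucinol ring around the finished stereocentre and delivers C8a–OH free, C7–O silylated and C5–O benzylated. The precursor is (R)-ArCH(CH3)C≡C–OSi(i-Pr)3 (Ar = 4-benzyloxyphenyl), reached through acetylide oxidation so that no alpha-aryl ester meets strong base. Ring C is then added under basic or weakly acidic conditions only.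

Key step: step 8

Assumption: the target SMILES is read as (R) at the benzylic carbon (C8 of ring A > 4-hydroxyphenyl > CH3 > H). Compounds 13 and 22 and anhydrous t-BuOOH in decane are taken as catalogue items.

Remark: without the silyl group, the two oxygens flanking C8 are equivalent by rotation about the C8–CH bond. The distinction that must never be lost is therefore that of C5–O, and no reagent able to cleave the C5 benzyl ether is used before ring C is closed. Enantiopurity should be checked on a chiral HPLC phase at 9 and at 20.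

Step 1
Reactants: 1 4-(benzyloxy)phenylacetic acid; 2 (4R)-4-benzyl-1,3-oxazolidin-2-one
Product: 4 (4R)-4-benzyl-3-{[4-(benzyloxy)phenyl]acetyl}-1,3-oxazolidin-2-one, via mixed pivalic anhydride 3 (not isolated)
Conditions: t-BuCOCl, Et3N, THF, −20 °C; then LiCl, 2, −20 °C → rt
Reagents that add atoms: none
Why: LiCl-assisted N-acylation of the Evans auxiliary by the mixed anhydride takes place at the less hindered arylacetyl carbonyl and avoids an acid chloride that could collapse to a ketene.

Step 2
Reactants: 4 (4R)-4-benzyl-3-{[4-(benzyloxy)phenyl]acetyl}-1,3-oxazolidin-2-one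
Product: 6 (4R)-4-benzyl-3-{(2R)-2-[4-(benzyloxy)phenyl]propanoyl}-1,3-oxazolidin-2-one, via sodium Z-enolate 5 (not isolated)
Conditions: NaN(SiMe3)2 (1.1 equiv), THF, −78 °C; MeI (5 equiv), −78 → −40 °C; AcOH quench
Reagents that add atoms: iodomethane, CI
Why: In this Evans asymmetric alkylation the sodium-chelated Z-enolate is methylated on the face opposite the C4 benzyl group of the (R)-auxiliary, which sets the (R) centre, and the minor diastereomer can be removed by chromatography or crystallisation.

Step 3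
Reactants: 6 (4R)-4-benzyl-3-{(2R)-2-[4-(benzyloxy)phenyl]propanoyl}-1,3-oxazolidin-2-one
Product: 7 (2R)-2-[4-(benzyloxy)phenyl]propan-1-ol
Conditions: LiBH4, H2O (1 equiv), Et2O, 0 °C
Reagents that add atoms: none
Why: Reductive cleavage of the imide by LiBH4 attacks the exocyclic carbonyl under essentially non-basic conditions, so the auxiliary is released without epimerising the alpha-aryl centre.

Step 4
Reactants: 7 (2R)-2-[4-(benzyloxy)phenyl]propan-1-ol
Product: 8 (2R)-2-[4-(benzyloxy)phenyl]propanal
Conditions: Dess–Martin periodinane, NaHCO3, CH2Cl2, 0 °C → rt; crude product used at once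
Reagents that add atoms: none
Why: Dess–Martin oxidation needs no amine base, and the bicarbonate buffer removes the acetic acid that could enolise the configurationally sensitive 2-arylpropanal, which is carried on without chromatography.

Step 5
Reactants: 8 (2R)-2-[4-(benzyloxy)phenyl]propanal
Product: 9 1-(benzyloxy)-4-[(2S)-4,4-dibromobut-3-en-2-yl]benzene
Conditions: CBr4, PPh3, CH2Cl2, 0 °C (ylide preformed); then 8, 0 °C
Reagents that add atoms: carbon tetrabromide, BrC(Br)(Br)Br
Why: Ramirez dibromoolefination (first stage of the Corey–Fuchs sequence) uses a weakly basic ylide that adds to the aldehyde faster than it enolises it, after which the centre is no longer alpha to a carbonyl group and the descriptor becomes S only because aryl now outranks the alkenyl carbon.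

Step 6
Reactants: 9 1-(benzyloxy)-4-[(2S)-4,4-dibromobut-3-en-2-yl]benzene
Product: 12 triisopropyl({(3R)-3-[4-(benzyloxy)phenyl]but-1-yn-1-yl}oxy)silane, via lithium acetylide 10 (not isolated), via lithium ynolate 11 (not isolated)
Conditions: n-BuLi (2.0 equiv), THF, −78 °C; LiOOt-Bu [t-BuOOH, LiN(SiMe3)2, THF, −78 °C], −78 → 0 °C; i-Pr3SiOTf, −78 → 0 °C
Reagents that add atoms: tert-butyl hydroperoxide, CC(C)(C)OO; triisopropylsilyl trifluoromethanesulfonate, CC(C)[Si](OS(=O)(=O)C(F)(F)F)(C(C)C)C(C)C
Why: The second stage of the Corey–Fuchs sequence gives the acetylide, nucleophilic displacement on the peroxide oxygen of LiOOt-Bu (acetylide-to-ynolate oxidation) gives the ynolate, and the bulky silyl triflate reacts at oxygen and not at carbon, while the negative charge on 10 and 11 shields the propargylic C–H as long as no excess n-BuLi is present.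

Step 7
Reactants: 13 3-ethoxycyclobut-2-en-1-one; 14 benzyl alcohol
Product: 15 3-(benzyloxy)cyclobut-2-en-1-one
Conditions: 14 (3 equiv), pyridinium p-toluenesulfonate (5 mol %), toluene, 45 °C, reduced pressure (EtOH removed)
Reagents that add atoms: none
Why: Acid-catalysed addition–elimination at C3 of the vinylogous ester, the alcohol counterpart of its known hydrolysis to cyclobutane-1,3-dione, is driven by removal of ethanol at a temperature well below that of electrocyclic ring opening, so no vinylketene is trapped by the alcohol.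

Step 8
Reactants: 12 triisopropyl({(3R)-3-[4-(benzyloxy)phenyl]but-1-yn-1-yl}oxy)silane; 15 3-(benzyloxy)cyclobut-2-en-1-one
Product: 20 5-(benzyloxy)-2-{(1R)-1-[4-(benzyloxy)phenyl]ethyl}-3-[(triisopropylsilyl)oxy]phenol, via vinylketene 16 (not isolated), via alkenylcyclobutenone 17 (not isolated), via dienylketene 18 (not isolated), via cyclohexadienone 19 (not isolated)
Conditions: degassed toluene, 110 °C, 15 (1.4 equiv) added over 6 h by syringe pump; then 125 °C, sealed vessel
Reagents that add atoms: none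
Why: Danheiser benzannulation: conrotatory four-electron opening of 15 releases vinylketene 16, whose carbonyl carbon is attacked by the oxygen-remote, nucleophilic alkyne carbon of 12 in a [2+2] cycloaddition that forms C8a–C8 and C6–C7 and gives the 4-alkenylcyclobut-2-enone 17. Reversible four-electron opening of 17 gives dienylketene 18, ring A closes by a thermal disrotatory six-electron electrocyclisation that forms C4a–C8a, and tautomerisation of dienone 19 gives the phenol. The closest known chemistry is the reaction of 3-alkylcyclobutenones with triisopropylsiloxyalkynes bearing secondary propargylic carbons, which gives 2-alkylresorcinol monosilyl ethers, and the formation of 3,5-dialkoxyphenols on heating alkoxyacetylenes, which runs through 3-alkoxycyclobutenones, indicates that oxygen at C3 of the cyclobutenone is tolerated. No lasting stereocentre is created (C4 of 17 is lost on aromatisation), and the propargylic centre is a spectator because no bond to it is made or broken and neither acid nor base is present. The only selectivity needed is the orientation of the [2+2] step, which the polarisation of the siloxyalkyne fixes, so the ketene oxygen ends as free C8a–OH, the silyloxy group at C7 and the benzyloxy group at C5. Slow addition of 15 keeps the concentration of 16 low, which should suppress ketene dimerisation and acylation of the hindered product phenol.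

Step 9
Reactants: 20 5-(benzyloxy)-2-{(1R)-1-[4-(benzyloxy)phenyl]ethyl}-3-[(triisopropylsilyl)oxy]phenol
Product: 21 3-(benzyloxy)-6-{(1R)-1-[4-(benzyloxy)phenyl]ethyl}-2-bromo-5-[(triisopropylsilyl)oxy]phenol
Conditions: NBS (1.0 equiv), i-Pr2NH (10 mol %), CH2Cl2, −78 → 0 °C, dark
Reagents that add atoms: N-bromosuccinimide, O=C1CCC(=O)N1Br
Why: Amine-catalysed ortho-bromination of a phenol, in which the N-bromoamine is delivered through hydrogen bonding to the hydroxyl, should select C4a as the only free ortho position, while C6 is screened by the triisopropylsilyl group that the C8 side chain forces to lean over it.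

Step 10
Reactants: 21 3-(benzyloxy)-6-{(1R)-1-[4-(benzyloxy)phenyl]ethyl}-2-bromo-5-[(triisopropylsilyl)oxy]phenol; 22 N,2-dimethoxy-N-methylacetamide
Product: 24 1-{6-(benzyloxy)-3-[(1R)-1-[4-(benzyloxy)phenyl]ethyl]-2-hydroxy-4-[(triisopropylsilyl)oxy]phenyl}-2-methoxyethan-1-one, via dilithio species 23 (not isolated)
Conditions: n-BuLi (2.1 equiv), THF, −78 °C; 22 (1.5 equiv), −78 → 0 °C; aq NH4Cl
Reagents that add atoms: none
Why: Deprotonation and bromine–lithium exchange give the O,C-dilithio arene, whose addition to the amide stops at the chelated tetrahedral adduct (Weinreb ketone synthesis), so the methoxyacetyl group enters at C4a without a Lewis acid that could cleave the C5 benzyl ether or ionise the C8–CH bond.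

Step 11
Reactants: 24 1-{6-(benzyloxy)-3-[(1R)-1-[4-(benzyloxy)phenyl]ethyl]-2-hydroxy-4-[(triisopropylsilyl)oxy]phenyl}-2-methoxyethan-1-one; 25 4-methoxybenzoyl chloride
Product: 27 5-(benzyloxy)-8-{(1R)-1-[4-(benzyloxy)phenyl]ethyl}-3-methoxy-2-(4-methoxyphenyl)-7-[(triisopropylsilyl)oxy]-4H-chromen-4-one, via diketone 26 (not isolated)
Conditions: LiN(SiMe3)2 (3.5 equiv), THF, −78 → −20 °C; 25 (1.1 equiv), −78 °C → rt; AcOH quench, concentrate; AcOH, 95 °C
Reagents that add atoms: none
Why: Aroylation of the phenoxide–enolate dianion (excess-base variant of the Baker–Venkataraman route, in which direct C-acylation and O-acylation followed by acyl shift converge on 26) is followed by cyclodehydration through the 2-hydroxyflavanone, which only the free C8a–OH can form because C5–O is benzylated and which ionises readily in warm acetic acid thanks to the 4-methoxyphenyl group.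

Step 12
Reactants: 27 5-(benzyloxy)-8-{(1R)-1-[4-(benzyloxy)phenyl]ethyl}-3-methoxy-2-(4-methoxyphenyl)-7-[(triisopropylsilyl)oxy]-4H-chromen-4-one
Product: 28 5-(benzyloxy)-8-{(1R)-1-[4-(benzyloxy)phenyl]ethyl}-7-hydroxy-3-methoxy-2-(4-methoxyphenyl)-4H-chromen-4-one
Conditions: Bu4NF, AcOH (1.1 equiv each), THF, 0 °C
Reagents that add atoms: none
Why: Fluoride-induced cleavage of the aryl silyl ether is fast at 0 °C, the acetic acid buffer protonates the liberated 7-phenoxide, and the benzyl and methyl ethers are inert.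

Step 13
Reactants: 28 5-(benzyloxy)-8-{(1R)-1-[4-(benzyloxy)phenyl]ethyl}-7-hydroxy-3-methoxy-2-(4-methoxyphenyl)-4H-chromen-4-one
Product: 29 5,7-dihydroxy-8-[(1R)-1-(4-hydroxyphenyl)ethyl]-3-methoxy-2-(4-methoxyphenyl)-4H-chromen-4-one
Conditions: H2 (1 atm), Pd/C (10 wt %), EtOAc–MeOH, rt
Reagents that add atoms: none
Why: Heterogeneous hydrogenolysis of the two aryl benzyl ethers proceeds at one atmosphere, where the tetrasubstituted C2=C3 bond of the chromone, the aryl methyl ethers and the C–C bonds of the diarylmethine centre should stay untouched.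

Compound list
1 | 4-(benzyloxy)phenylacetic acid | OC(=O)Cc1ccc(OCc2ccccc2)cc1 | starting material
2 | (4R)-4-benzyl-1,3-oxazolidin-2-one | O=C1N[C@H](Cc2ccccc2)CO1 | starting material
3 | [4-(benzyloxy)phenyl]acetic pivalic anhydride | CC(C)(C)C(=O)OC(=O)Cc1ccc(OCc2ccccc2)cc1 | intermediate
4 | (4R)-4-benzyl-3-{[4-(benzyloxy)phenyl]acetyl}-1,3-oxazolidin-2-one | O=C(Cc1ccc(OCc2ccccc2)cc1)N1[C@H](Cc2ccccc2)COC1=O | intermediate
5 | sodium Z-enolate of 4 | [Na+].[O-]/C(=C\c1ccc(OCc2ccccc2)cc1)N1[C@H](Cc2ccccc2)COC1=O | intermediate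
6 | (4R)-4-benzyl-3-{(2R)-2-[4-(benzyloxy)phenyl]propanoyl}-1,3-oxazolidin-2-one | O=C([C@H](C)c1ccc(OCc2ccccc2)cc1)N1[C@H](Cc2ccccc2)COC1=O | intermediate
7 | (2R)-2-[4-(benzyloxy)phenyl]propan-1-ol | OC[C@H](C)c1ccc(OCc2ccccc2)cc1 | intermediate
8 | (2R)-2-[4-(benzyloxy)phenyl]propanal | O=C[C@H](C)c1ccc(OCc2ccccc2)cc1 | intermediate
9 | 1-(benzyloxy)-4-[(2S)-4,4-dibromobut-3-en-2-yl]benzene | BrC(Br)=C[C@H](C)c1ccc(OCc2ccccc2)cc1 | intermediate
10 | lithium acetylide of 1-(benzyloxy)-4-[(2S)-but-3-yn-2-yl]benzene | [Li]C#C[C@H](C)c1ccc(OCc2ccccc2)cc1 | intermediate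
11 | lithium (3R)-3-[4-(benzyloxy)phenyl]but-1-yn-1-olate | [Li]OC#C[C@H](C)c1ccc(OCc2ccccc2)cc1 | intermediate
12 | triisopropyl({(3R)-3-[4-(benzyloxy)phenyl]but-1-yn-1-yl}oxy)silane | CC(C)[Si](OC#C[C@H](C)c1ccc(OCc2ccccc2)cc1)(C(C)C)C(C)C | intermediate
13 | 3-ethoxycyclobut-2-en-1-one | CCOC1=CC(=O)C1 | starting material
14 | benzyl alcohol | OCc1ccccc1 | starting material
15 | 3-(benzyloxy)cyclobut-2-en-1-one | O=C1C=C(OCc2ccccc2)C1 | intermediate
16 | 3-(benzyloxy)buta-1,3-dien-1-one (vinylketene) | O=C=CC(=C)OCc1ccccc1 | intermediate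
17 | 4-[1-(benzyloxy)ethenyl]-2-{(1R)-1-[4-(benzyloxy)phenyl]ethyl}-3-[(triisopropylsilyl)oxy]cyclobut-2-en-1-one (both C4 epimers) | O=C1C([C@H](C)c2ccc(OCc3ccccc3)cc2)=C(O[Si](C(C)C)(C(C)C)C(C)C)C1C(=C)OCc1ccccc1 | intermediate
18 | 5-(benzyloxy)-2-{(1R)-1-[4-(benzyloxy)phenyl]ethyl}-3-[(triisopropylsilyl)oxy]hexa-1,3,5-trien-1-one, ketene and enol ether termini cis across C3=C4 | O=C=C([C@H](C)c1ccc(OCc2ccccc2)cc1)/C(O[Si](C(C)C)(C(C)C)C(C)C)=C\C(=C)OCc1ccccc1 | intermediate
19 | 5-(benzyloxy)-2-{(1R)-1-[4-(benzyloxy)phenyl]ethyl}-3-[(triisopropylsilyl)oxy]cyclohexa-2,4-dien-1-one | O=C1CC(OCc2ccccc2)=CC(O[Si](C(C)C)(C(C)C)C(C)C)=C1[C@H](C)c1ccc(OCc2ccccc2)cc1 | intermediate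
20 | 5-(benzyloxy)-2-{(1R)-1-[4-(benzyloxy)phenyl]ethyl}-3-[(triisopropylsilyl)oxy]phenol | Oc1cc(OCc2ccccc2)cc(O[Si](C(C)C)(C(C)C)C(C)C)c1[C@H](C)c1ccc(OCc2ccccc2)cc1 | intermediate
21 | 3-(benzyloxy)-6-{(1R)-1-[4-(benzyloxy)phenyl]ethyl}-2-bromo-5-[(triisopropylsilyl)oxy]phenol | Oc1c(Br)c(OCc2ccccc2)cc(O[Si](C(C)C)(C(C)C)C(C)C)c1[C@H](C)c1ccc(OCc2ccccc2)cc1 | intermediate
22 | N,2-dimethoxy-N-methylacetamide | COCC(=O)N(C)OC | starting material
23 | O,C-dilithio derivative of 21 (lithium phenoxide, aryllithium at C4a) | [Li]Oc1c([Li])c(OCc2ccccc2)cc(O[Si](C(C)C)(C(C)C)C(C)C)c1[C@H](C)c1ccc(OCc2ccccc2)cc1 | intermediate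
24 | 1-{6-(benzyloxy)-3-[(1R)-1-[4-(benzyloxy)phenyl]ethyl]-2-hydroxy-4-[(triisopropylsilyl)oxy]phenyl}-2-methoxyethan-1-one | COCC(=O)c1c(O)c([C@H](C)c2ccc(OCc3ccccc3)cc2)c(O[Si](C(C)C)(C(C)C)C(C)C)cc1OCc1ccccc1 | intermediate
25 | 4-methoxybenzoyl chloride | COc1ccc(C(Cl)=O)cc1 | starting material
26 | 1-{6-(benzyloxy)-3-[(1R)-1-[4-(benzyloxy)phenyl]ethyl]-2-hydroxy-4-[(triisopropylsilyl)oxy]phenyl}-2-methoxy-3-(4-methoxyphenyl)propane-1,3-dione (C2 labile, unassigned) | COc1ccc(cc1)C(=O)C(OC)C(=O)c1c(O)c([C@H](C)c2ccc(OCc3ccccc3)cc2)c(O[Si](C(C)C)(C(C)C)C(C)C)cc1OCc1ccccc1 | intermediate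
27 | 5-(benzyloxy)-8-{(1R)-1-[4-(benzyloxy)phenyl]ethyl}-3-methoxy-2-(4-methoxyphenyl)-7-[(triisopropylsilyl)oxy]-4H-chromen-4-one | COc1ccc(-c2oc3c([C@H](C)c4ccc(OCc5ccccc5)cc4)c(O[Si](C(C)C)(C(C)C)C(C)C)cc(OCc4ccccc4)c3c(=O)c2OC)cc1 | intermediate
28 | 5-(benzyloxy)-8-{(1R)-1-[4-(benzyloxy)phenyl]ethyl}-7-hydroxy-3-methoxy-2-(4-methoxyphenyl)-4H-chromen-4-one | COc1ccc(-c2oc3c([C@H](C)c4ccc(OCc5ccccc5)cc4)c(O)cc(OCc4ccccc4)c3c(=O)c2OC)cc1 | intermediate
29 | 5,7-dihydroxy-8-[(1R)-1-(4-hydroxyphenyl)ethyl]-3-methoxy-2-(4-methoxyphenyl)-4H-chromen-4-one | COc1ccc(-c2oc3c([C@H](C)c4ccc(O)cc4)c(O)cc(O)c3c(=O)c2OC)cc1 | target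

Total step count: 13. Longest linear sequence: 12 steps (1 to 29 through steps 1–6 and 8–13). Step 7 is a one-step side branch.

Steps most likely to fail

1. Step 8 (key step).
- What may go wrong: the donor oxygen stabilises 15 as a vinylogous ester, so ring opening may need high temperatures. At those temperatures 12 may undergo an oxygen-to-carbon silyl shift. Vinylketene 16 may also oligomerise or acylate the product phenol faster than the alkyne intercepts it.
- Fallback: it sets out from 12 and 14 and comes back at 17, hence at 20. It generates 16 photochemically at room temperature instead of by electrocyclic opening. Acid-catalysed ketal exchange and loss of methanol from commercial 3,3-dimethoxybutan-2-one with 14 should give 3-(benzyloxy)but-3-en-2-one F1. Trifluoroacetylation of its kinetic lithium enolate (LiN(SiMe3)2, 2,2,2-trifluoroethyl trifluoroacetate, THF, −78 °C) should give 5-(benzyloxy)-1,1,1-trifluorohex-5-ene-2,4-dione F2. Detrifluoroacetylative diazo transfer (methanesulfonyl azide, Et3N, MeCN) should then give 3-(benzyloxy)-1-diazobut-3-en-2-one F3. Irradiation of F3 in the presence of 12 (CH2Cl2, 300 nm, rt) triggers a Wolff rearrangement to 16, which is trapped as 17. Brief heating in toluene completes the sequence to 20.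

2. Step 6.
- What may go wrong: oxygen transfer to the acetylide may be incomplete. Silylation may occur at carbon and give a silylketene. A partial propargyl–allenyl proton shift may erode the enantiopurity.
- Fallback: it sets out from 6 and comes back at 11, hence at 12. It reaches the ynolate by Kowalski ester homologation instead of acetylide oxidation. LiOH/H2O2 (THF–H2O, 0 °C) cleaves the auxiliary to (2R)-2-[4-(benzyloxy)phenyl]propanoic acid F4. EtI/KHCO3 in DMF gives ethyl (2R)-2-[4-(benzyloxy)phenyl]propanoate F5. Addition of F5 to LiCHBr2 (CH2Br2, lithium 2,2,6,6-tetramethylpiperidide, THF, −90 °C), followed by LiN(SiMe3)2, gives lithium (3R)-3-[4-(benzyloxy)phenyl]-1,1-dibromobut-1-en-2-olate F6. Bromine–lithium exchange with n-BuLi and a 1,2-shift of the chiral group with retention give 11, which is silylated as in the main route. This path is held in reserve because the carbenoid base can enolise the alpha-aryl ester.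

3. Step 10.
- What may go wrong: bromine–lithium exchange may be sluggish on the electron-rich phenoxide. Proton transfer to the aryllithium from the neighbouring benzyl ether or from the amide would return 20. The weakness could also lie one step earlier, in imperfect site selection during the bromination.
- Fallback: it sets out from 20 and comes back at 24, and it bypasses the halide altogether. Casnati–Skattebøl formylation (MgCl2, Et3N, paraformaldehyde, MeCN, reflux) can only strike the single free ortho position C4a. It should give 6-(benzyloxy)-3-{(1R)-1-[4-(benzyloxy)phenyl]ethyl}-2-hydroxy-4-[(triisopropylsilyl)oxy]benzaldehyde F7. Addition of methoxymethyllithium (Bu3SnCH2OMe, n-BuLi, 2.2 equiv, THF, −78 °C) gives 1-{6-(benzyloxy)-3-[(1R)-1-[4-(benzyloxy)phenyl]ethyl]-2-hydroxy-4-[(triisopropylsilyl)oxy]phenyl}-2-methoxyethan-1-ol F8 as a mixture of carbinol epimers. Oxidation with MnO2 in CH2Cl2 gives 24.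

Further compounds
F1 | step 8 | 3-(benzyloxy)but-3-en-2-one | C=C(OCc1ccccc1)C(C)=O
F2 | step 8 | 5-(benzyloxy)-1,1,1-trifluorohex-5-ene-2,4-dione | C=C(OCc1ccccc1)C(=O)CC(=O)C(F)(F)F
F3 | step 8 | 3-(benzyloxy)-1-diazobut-3-en-2-one | C=C(OCc1ccccc1)C(=O)C=[N+]=[N-]
F4 | step 6 | (2R)-2-[4-(benzyloxy)phenyl]propanoic acid | OC(=O)[C@H](C)c1ccc(OCc2ccccc2)cc1
F5 | step 6 | ethyl (2R)-2-[4-(benzyloxy)phenyl]propanoate | CCOC(=O)[C@H](C)c1ccc(OCc2ccccc2)cc1
F6 | step 6 | lithium (3R)-3-[4-(benzyloxy)phenyl]-1,1-dibromobut-1-en-2-olate | [Li+].[O-]C(=C(Br)Br)[C@H](C)c1ccc(OCc2ccccc2)cc1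
F7 | step 10 | 6-(benzyloxy)-3-{(1R)-1-[4-(benzyloxy)phenyl]ethyl}-2-hydroxy-4-[(triisopropylsilyl)oxy]benzaldehyde | O=Cc1c(O)c([C@H](C)c2ccc(OCc3ccccc3)cc2)c(O[Si](C(C)C)(C(C)C)C(C)C)cc1OCc1ccccc1
F8 | step 10 | 1-{6-(benzyloxy)-3-[(1R)-1-[4-(benzyloxy)phenyl]ethyl]-2-hydroxy-4-[(triisopropylsilyl)oxy]phenyl}-2-methoxyethan-1-ol (both carbinol epimers) | COCC(O)c1c(O)c([C@H](C)c2ccc(OCc3ccccc3)cc2)c(O[Si](C(C)C)(C(C)C)C(C)C)cc1OCc1ccccc1
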